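**Strategy.** Everything rests on opening ring A at its C1–C2 bond. Ring A alternates oxygen-bearing carbons (C2, C4, C6) with carbon-bearing ones (C1 acyl, C3 and C5 arylmethyl), which is the imprint of a folded 3,5,7-trioxo ester. One magnesium-methoxide Claisen cyclisation closes the ring, forms C1–C2 and aromatises it. The precursor is methyl (8R)-2,4-bis(arylmethyl)-8-methyl-3,5,7-trioxodecanoate. It is assembled from the ester end: self-Claisen of one side-ring propanoate installs both arylmethyl groups, and the (R)-acyl unit is added last as a Weinreb amide. The side rings carry benzyl ethers, and their acetyl groups travel as triisopropylsilyl enol ethers, which form at oxygen and so avoid ketalising a doubly ortho-flanked carbonyl.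

Key step: step 12

Remark: ring A is numbered from the acyl-bearing carbon (C1) and the open chain from the ester carbon; in names ArT = 2,6-bis(benzyloxy)-4-methoxy-3-methyl-5-[1-(triisopropylsilyloxy)ethenyl]phenyl and ArK = 3-acetyl-2,6-bis(benzyloxy)-4-methoxy-5-methylphenyl; 2,4,6-trihydroxytoluene is assumed to be purchasable.

**Route**

Step 1
Reactants: 1 2,4,6-trihydroxytoluene
Product: 3 2,4,6-trihydroxy-3-methylbenzaldehyde, via aryl iminium chloride 2 (not isolated)
Conditions: POCl3 (1.1 equiv), DMF, EtOAc, 0 °C → rt; then H2O, 50 °C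
Reagents that add atoms: N,N-dimethylformamide CN(C)C=O; water O
Why: Vilsmeier–Haack formylation, in which the chloroiminium ion attacks one of the two equivalent free ring positions and the first formyl group deactivates the ring against a second.

Step 2
Reactants: 3 2,4,6-trihydroxy-3-methylbenzaldehyde
Product: 4 2,6-dihydroxy-4-methoxy-3-methylbenzaldehyde
Conditions: MeI (1.05 equiv), K2CO3 (1.0 equiv), DMF, 0 °C → rt
Reagents that add atoms: iodomethane CI
Why: Williamson etherification under chelation control, since both ortho hydroxyls are hydrogen-bonded to the formyl oxygen and one equivalent of base should alkylate only the more acidic, unchelated para hydroxyl.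

Step 3
Reactants: 4 2,6-dihydroxy-4-methoxy-3-methylbenzaldehyde
Product: 5 2,6-bis(benzyloxy)-4-methoxy-3-methylbenzaldehyde
Conditions: BnBr (2.5 equiv), K2CO3 (2.5 equiv), DMF, 60 °C
Reagents that add atoms: benzyl bromide BrCc1ccccc1
Why: Exhaustive Williamson benzylation, in which warming with excess base breaks the chelates and etherifies both remaining phenols while the formyl group suppresses C-benzylation.

Step 4
Reactants: 5 2,6-bis(benzyloxy)-4-methoxy-3-methylbenzaldehyde; 6 trimethyl phosphonoacetate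
Product: 7 methyl (2E)-3-[2,6-bis(benzyloxy)-4-methoxy-3-methylphenyl]prop-2-enoate
Conditions: NaH, THF, 0 °C → rt
Reagents that add atoms: none
Why: Horner–Wadsworth–Emmons olefination of a non-enolisable aldehyde with a stabilised phosphonate anion, which should give the (E)-cinnamate.

Step 5
Reactants: 7 methyl (2E)-3-[2,6-bis(benzyloxy)-4-methoxy-3-methylphenyl]prop-2-enoate
Product: 8 methyl 3-[2,6-bis(benzyloxy)-4-methoxy-3-methylphenyl]propanoate
Conditions: NaBH4, NiCl2·6H2O (0.2 equiv), MeOH/THF, 0 °C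
Reagents that add atoms: none
Why: Conjugate reduction with nickel boride formed in the flask should saturate the enoate C=C bond while leaving aryl benzyl ethers and the ester untouched.

Step 6
Reactants: 8 methyl 3-[2,6-bis(benzyloxy)-4-methoxy-3-methylphenyl]propanoate
Product: 9 methyl 3-[3-acetyl-2,6-bis(benzyloxy)-4-methoxy-5-methylphenyl]propanoate
Conditions: AcOH (3 equiv) premixed with (CF3CO)2O (1.5 equiv), CH2Cl2, 0 °C → rt
Reagents that add atoms: acetic acid CC(=O)O
Why: Friedel–Crafts acylation by the mixed anhydride at the single free ring position (between OMe and OBn) of a tri-oxygenated arene, which needs no metal Lewis acid and should therefore spare the benzyl ethers.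

Step 7
Reactants: 9 methyl 3-[3-acetyl-2,6-bis(benzyloxy)-4-methoxy-5-methylphenyl]propanoate
Product: 10 methyl 3-{2,6-bis(benzyloxy)-4-methoxy-3-methyl-5-[1-(triisopropylsilyloxy)ethenyl]phenyl}propanoate
Conditions: TIPSOTf (1.3 equiv), Et3N (2 equiv), CH2Cl2, 0 °C → rt
Reagents that add atoms: triisopropylsilyl trifluoromethanesulfonate CC(C)[Si](OS(=O)(=O)C(F)(F)F)(C(C)C)C(C)C
Why: Enol silylation by soft enolisation, in which silicon goes to the exposed carbonyl oxygen and the amine removes a methyl proton, so the twisted ketone is masked without attack at its hindered carbon and the ester is not enolised.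

Step 8
Reactants: 10 methyl 3-{2,6-bis(benzyloxy)-4-methoxy-3-methyl-5-[1-(triisopropylsilyloxy)ethenyl]phenyl}propanoate (two molecules)
Product: 11 methyl 5-ArT-2-(ArT-methyl)-3-oxopentanoate (racemic)
Conditions: NaH (0.6 equiv per ester), MeOH (cat.), THF, 65 °C; then AcOH
Reagents that add atoms: none
Why: Claisen self-condensation driven by deprotonation of the β-keto ester, which places both arylmethyl groups on the future C2 and C4 in one step; the silyl enol ether has no acidic proton.

Step 9
Reactants: 11 methyl 5-ArT-2-(ArT-methyl)-3-oxopentanoate; 12 N-methoxy-N-methylacetamide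
Product: 13 methyl 2,4-bis(ArT-methyl)-3,5-dioxohexanoate (diastereomer mixture)
Conditions: LDA (commercial solution, 2.3 equiv), THF, 0 °C; then 12, −78 → 0 °C; then AcOH, pH 5 buffer
Reagents that add atoms: none
Why: γ-Acylation of a β-keto ester dianion with a Weinreb amide, in which the more basic γ-carbanion adds and the chelated tetrahedral adduct persists until work-up, so neither over-addition nor loss of a second equivalent of dianion is expected.

Step 10
Reactants: 14 (R)-2-methylbutanoic acid
Product: 16 (2R)-N-methoxy-N,2-dimethylbutanamide, via acyl imidazolide 15 (not isolated)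
Conditions: CDI (1.1 equiv), CH2Cl2, 0 °C → rt; then MeNHOMe·HCl (1.2 equiv), rt
Reagents that add atoms: N,O-dimethylhydroxylamine hydrochloride Cl.CNOC
Why: Weinreb amide formation through the acyl imidazolide, a neutral activation under which the simple alkyl-substituted α-centre should keep its (R) configuration.

Step 11
Reactants: 13 methyl 2,4-bis(ArT-methyl)-3,5-dioxohexanoate; 16 (2R)-N-methoxy-N,2-dimethylbutanamide
Product: 17 methyl (8R)-2,4-bis(ArT-methyl)-8-methyl-3,5,7-trioxodecanoate (epimer mixture at C2 and C4)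
Conditions: LDA (commercial solution, 3.3 equiv), THF, 0 °C; then 16, −78 → −20 °C; then AcOH at −78 °C, pH 5 buffer
Reagents that add atoms: none
Why: Terminal acylation of a diketo ester trianion with a Weinreb amide, in which the last-formed methyl carbanion is the most nucleophilic site and the (R)-centre enters as the electrophile, held in a chelated adduct until the acidic quench and so not exposed to enolisation.

Step 12
Reactants: 17 methyl (8R)-2,4-bis(ArT-methyl)-8-methyl-3,5,7-trioxodecanoate
Product: 19 (2R)-1-[2,4,6-trihydroxy-3,5-bis(ArT-methyl)phenyl]-2-methylbutan-1-one, via 2-acylcyclohexane-1,3,5-trione tautomer 18 (not isolated)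
Conditions: Mg(OMe)2 (6 equiv), MeOH/THF, rt → 45 °C; then AcOH to pH 5
Reagents that add atoms: none
Why: Magnesium methoxide turns the 5,7-diketone into its chelated enolate, whose central carbon (chain C6, future ring C1) adds to the methyl ester carbonyl (future ring C2) and expels methoxide, and the resulting trione 18 enolises to the aromatic triol. The closest known reaction type is the base-mediated Claisen (Dieckmann-type) cyclisation of 3,5,7-trioxoalkanoate esters to acylphloroglucinols. Ring A closes by a 6-exo-trig C-acylation, with C1–C2 as the only new bond. No stereocentre is created: the C2/C4 epimers of 17 converge because both carbons become sp2, and the (R)-methine is expected to survive because the neighbouring 1,3-dicarbonyl is already a magnesium enolate, which disfavours a second deprotonation next to it. The step needs C-acylation to win over aldol closure and over O-acylation; the aldol path from the ester α-carbon would create a quaternary carbon (it carries an arylmethyl group), cannot aromatise and is reversible, and the 4-hydroxy-2-pyranone from O-acylation is reopened by methoxide, so the aromatic product should be the sink.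

Step 13
Reactants: 19 (2R)-1-[2,4,6-trihydroxy-3,5-bis(ArT-methyl)phenyl]-2-methylbutan-1-one
Product: 20 (2R)-1-[2,4,6-trihydroxy-3,5-bis(ArK-methyl)phenyl]-2-methylbutan-1-one
Conditions: 1 M aq. HCl (cat.), THF, 0 °C → rt
Reagents that add atoms: none
Why: Acid hydrolysis of silyl enol ethers, in which protonation at the methylene carbon and loss of silanol should return both acetyl groups while benzyl ethers and the diarylmethane links tolerate dilute acid at room temperature.

Step 14
Reactants: 20 (2R)-1-[2,4,6-trihydroxy-3,5-bis(ArK-methyl)phenyl]-2-methylbutan-1-one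
Product: 21 (2R)-1-{3,5-bis[(3-acetyl-2,6-dihydroxy-4-methoxy-5-methylphenyl)methyl]-2,4,6-trihydroxyphenyl}-2-methylbutan-1-one (CNP0201397.1)
Conditions: H2 (1 atm), Pd/C, EtOAc/MeOH, rt
Reagents that add atoms: none
Why: Catalytic hydrogenolysis of the four aryl benzyl ethers, under which the hydrogen-bonded aryl ketones, the CH2 bridges and the stereocentre should be inert.

**Compound list**

1 | 2,4,6-trihydroxytoluene | Cc1c(O)cc(O)cc1O | starting material
2 | [(2,4,6-trihydroxy-3-methylphenyl)methylidene]dimethylammonium chloride | C[N+](C)=Cc1c(O)c(C)c(O)cc1O.[Cl-] | intermediate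
3 | 2,4,6-trihydroxy-3-methylbenzaldehyde | O=Cc1c(O)c(C)c(O)cc1O | intermediate
4 | 2,6-dihydroxy-4-methoxy-3-methylbenzaldehyde | O=Cc1c(O)c(C)c(OC)cc1O | intermediate
5 | 2,6-bis(benzyloxy)-4-methoxy-3-methylbenzaldehyde | O=Cc1c(OCc2ccccc2)c(C)c(OC)cc1OCc1ccccc1 | intermediate
6 | trimethyl phosphonoacetate | COC(=O)CP(=O)(OC)OC | starting material
7 | methyl (2E)-3-[2,6-bis(benzyloxy)-4-methoxy-3-methylphenyl]prop-2-enoate | COC(=O)/C=C/c1c(OCc2ccccc2)c(C)c(OC)cc1OCc1ccccc1 | intermediate
8 | methyl 3-[2,6-bis(benzyloxy)-4-methoxy-3-methylphenyl]propanoate | COC(=O)CCc1c(OCc2ccccc2)c(C)c(OC)cc1OCc1ccccc1 | intermediate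
9 | methyl 3-[3-acetyl-2,6-bis(benzyloxy)-4-methoxy-5-methylphenyl]propanoate | COC(=O)CCc1c(OCc2ccccc2)c(C)c(OC)c(C(C)=O)c1OCc1ccccc1 | intermediate
10 | methyl 3-{2,6-bis(benzyloxy)-4-methoxy-3-methyl-5-[1-(triisopropylsilyloxy)ethenyl]phenyl}propanoate | COC(=O)CCc1c(OCc2ccccc2)c(C)c(OC)c(C(=C)O[Si](C(C)C)(C(C)C)C(C)C)c1OCc1ccccc1 | intermediate
11 | methyl 5-ArT-2-(ArT-methyl)-3-oxopentanoate (racemic) | COC(=O)C(Cc1c(OCc2ccccc2)c(C)c(OC)c(C(=C)O[Si](C(C)C)(C(C)C)C(C)C)c1OCc1ccccc1)C(=O)CCc1c(OCc2ccccc2)c(C)c(OC)c(C(=C)O[Si](C(C)C)(C(C)C)C(C)C)c1OCc1ccccc1 | intermediate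
12 | N-methoxy-N-methylacetamide | CC(=O)N(C)OC | starting material
13 | methyl 2,4-bis(ArT-methyl)-3,5-dioxohexanoate (diastereomer mixture) | COC(=O)C(Cc1c(OCc2ccccc2)c(C)c(OC)c(C(=C)O[Si](C(C)C)(C(C)C)C(C)C)c1OCc1ccccc1)C(=O)C(Cc1c(OCc2ccccc2)c(C)c(OC)c(C(=C)O[Si](C(C)C)(C(C)C)C(C)C)c1OCc1ccccc1)C(C)=O | intermediate
14 | (R)-2-methylbutanoic acid | CC[C@@H](C)C(O)=O | starting material
15 | 1-[(2R)-2-methylbutanoyl]imidazole | CC[C@@H](C)C(=O)n1ccnc1 | intermediate
16 | (2R)-N-methoxy-N,2-dimethylbutanamide | CC[C@@H](C)C(=O)N(C)OC | intermediate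
17 | methyl (8R)-2,4-bis(ArT-methyl)-8-methyl-3,5,7-trioxodecanoate (epimer mixture at C2 and C4) | CC[C@@H](C)C(=O)CC(=O)C(Cc1c(OCc2ccccc2)c(C)c(OC)c(C(=C)O[Si](C(C)C)(C(C)C)C(C)C)c1OCc1ccccc1)C(=O)C(Cc1c(OCc2ccccc2)c(C)c(OC)c(C(=C)O[Si](C(C)C)(C(C)C)C(C)C)c1OCc1ccccc1)C(=O)OC | intermediate
18 | 2-[(2R)-2-methylbutanoyl]-4,6-bis(ArT-methyl)cyclohexane-1,3,5-trione | CC[C@@H](C)C(=O)C1C(=O)C(Cc2c(OCc3ccccc3)c(C)c(OC)c(C(=C)O[Si](C(C)C)(C(C)C)C(C)C)c2OCc2ccccc2)C(=O)C(Cc2c(OCc3ccccc3)c(C)c(OC)c(C(=C)O[Si](C(C)C)(C(C)C)C(C)C)c2OCc2ccccc2)C1=O | intermediate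
19 | (2R)-1-[2,4,6-trihydroxy-3,5-bis(ArT-methyl)phenyl]-2-methylbutan-1-one | CC[C@@H](C)C(=O)c1c(O)c(Cc2c(OCc3ccccc3)c(C)c(OC)c(C(=C)O[Si](C(C)C)(C(C)C)C(C)C)c2OCc2ccccc2)c(O)c(Cc2c(OCc3ccccc3)c(C)c(OC)c(C(=C)O[Si](C(C)C)(C(C)C)C(C)C)c2OCc2ccccc2)c1O | intermediate
20 | (2R)-1-[2,4,6-trihydroxy-3,5-bis(ArK-methyl)phenyl]-2-methylbutan-1-one | CC[C@@H](C)C(=O)c1c(O)c(Cc2c(OCc3ccccc3)c(C)c(OC)c(C(C)=O)c2OCc2ccccc2)c(O)c(Cc2c(OCc3ccccc3)c(C)c(OC)c(C(C)=O)c2OCc2ccccc2)c1O | intermediate
21 | (2R)-1-{3,5-bis[(3-acetyl-2,6-dihydroxy-4-methoxy-5-methylphenyl)methyl]-2,4,6-trihydroxyphenyl}-2-methylbutan-1-one | CC[C@@H](C)C(=O)c1c(O)c(Cc2c(O)c(C)c(OC)c(C(C)=O)c2O)c(O)c(Cc2c(O)c(C)c(OC)c(C(C)=O)c2O)c1O | target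

**Counts**

Total steps: 14. Longest linear sequence: 13 (steps 1–9 and 11–14; step 10 is a one-step branch).

**Steps most likely to fail**

Step 12. The ring closure may run through oxygen to a 4-hydroxy-2-pyranone that reopens only slowly under magnesium chelation. Methoxide may also cleave the 2-methylbutanoyl group by retro-Claisen attack, or the methine may epimerise on prolonged heating. The fallback buys ring A as an arene and makes the two CH2 bridges last. From 1, acetylation (Ac2O, BF3·OEt2) would give 1-(2,4,6-trihydroxy-3-methylphenyl)ethanone F1. BnBr/K2CO3 (2 equiv) should etherify the 4- and 6-hydroxyls and leave the hindered, chelated hydroxyl between acetyl and methyl, giving 1-[4,6-bis(benzyloxy)-2-hydroxy-3-methylphenyl]ethanone F2. MeI/K2CO3 would then give 1-[4,6-bis(benzyloxy)-2-methoxy-3-methylphenyl]ethanone F3, and H2 with Pd/C would give 1-(4,6-dihydroxy-2-methoxy-3-methylphenyl)ethanone F4. A Mannich reaction (aq. CH2O, Me2NH, EtOH) at the only free ring position would give 1-{3-[(dimethylamino)methyl]-2,4-dihydroxy-6-methoxy-5-methylphenyl}ethanone F5. From 14, (COCl)2 would give (R)-2-methylbutanoyl chloride F6, and Friedel–Crafts acylation of phloroglucinol (AlCl3, PhNO2/CH2Cl2) would give (2R)-2-methyl-1-(2,4,6-trihydroxyphenyl)butan-1-one F7. Heating F7 with two equivalents of F5 in dioxane (amine loss to the ortho-quinone methide, trapped at C3 and C5 of ring A) should give 21 directly, where the fallback rejoins the route.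

Step 11. The third deprotonation may be incomplete, the terminal carbanion may take a proton from the amide instead of adding to it (loss of material and of enantiopurity), or it may attack the ester within the same molecule. The fallback lowers the charge by working on the lactone. From 13, DBU in toluene at 80 °C should give 4-hydroxy-6-methyl-3,5-bis(ArT-methyl)-2H-pyran-2-one F8. Its dianion (LDA, 2.2 equiv, THF, −78 °C) would be acylated at the 6-methyl group with 16 to give 4-hydroxy-6-[(3R)-3-methyl-2-oxopentyl]-3,5-bis(ArT-methyl)-2H-pyran-2-one F9. Under the conditions of step 12, methoxide should open F9 to 17 in the flask, where the fallback rejoins the route, and 17 would be carried on to 19.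

Step 9. Acylation of the hindered secondary γ-carbanion may be slow and lose out to proton transfer from the acetamide methyl group. The fallback uses an aldehyde as the electrophile and adjusts the oxidation level afterwards. The dianion of 11 (LDA, 2.3 equiv) would add to acetaldehyde at −78 °C in an aldol reaction to give methyl 2,4-bis(ArT-methyl)-5-hydroxy-3-oxohexanoate F10. Dess–Martin periodinane (NaHCO3, CH2Cl2) should then oxidise F10 to 13, where the fallback rejoins the route.

**Further compounds**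

F1 | step 12 | 1-(2,4,6-trihydroxy-3-methylphenyl)ethanone | CC(=O)c1c(O)c(C)c(O)cc1O
F2 | step 12 | 1-[4,6-bis(benzyloxy)-2-hydroxy-3-methylphenyl]ethanone | CC(=O)c1c(O)c(C)c(OCc2ccccc2)cc1OCc1ccccc1
F3 | step 12 | 1-[4,6-bis(benzyloxy)-2-methoxy-3-methylphenyl]ethanone | CC(=O)c1c(OC)c(C)c(OCc2ccccc2)cc1OCc1ccccc1
F4 | step 12 | 1-(4,6-dihydroxy-2-methoxy-3-methylphenyl)ethanone | CC(=O)c1c(OC)c(C)c(O)cc1O
F5 | step 12 | 1-{3-[(dimethylamino)methyl]-2,4-dihydroxy-6-methoxy-5-methylphenyl}ethanone | CC(=O)c1c(OC)c(C)c(O)c(CN(C)C)c1O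
F6 | step 12 | (R)-2-methylbutanoyl chloride | CC[C@@H](C)C(Cl)=O
F7 | step 12 | (2R)-2-methyl-1-(2,4,6-trihydroxyphenyl)butan-1-one | CC[C@@H](C)C(=O)c1c(O)cc(O)cc1O
F8 | step 11 | 4-hydroxy-6-methyl-3,5-bis(ArT-methyl)-2H-pyran-2-one | CC1=C(Cc2c(OCc3ccccc3)c(C)c(OC)c(C(=C)O[Si](C(C)C)(C(C)C)C(C)C)c2OCc2ccccc2)C(O)=C(Cc2c(OCc3ccccc3)c(C)c(OC)c(C(=C)O[Si](C(C)C)(C(C)C)C(C)C)c2OCc2ccccc2)C(=O)O1
F9 | step 11 | 4-hydroxy-6-[(3R)-3-methyl-2-oxopentyl]-3,5-bis(ArT-methyl)-2H-pyran-2-one | CC[C@@H](C)C(=O)CC1=C(Cc2c(OCc3ccccc3)c(C)c(OC)c(C(=C)O[Si](C(C)C)(C(C)C)C(C)C)c2OCc2ccccc2)C(O)=C(Cc2c(OCc3ccccc3)c(C)c(OC)c(C(=C)O[Si](C(C)C)(C(C)C)C(C)C)c2OCc2ccccc2)C(=O)O1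
F10 | step 9 | methyl 2,4-bis(ArT-methyl)-5-hydroxy-3-oxohexanoate | COC(=O)C(Cc1c(OCc2ccccc2)c(C)c(OC)c(C(=C)O[Si](C(C)C)(C(C)C)C(C)C)c1OCc1ccccc1)C(=O)C(Cc1c(OCc2ccccc2)c(C)c(OC)c(C(=C)O[Si](C(C)C)(C(C)C)C(C)C)c1OCc1ccccc1)C(C)O
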